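The route disconnects the arene ring (C4a, C5–C8, C8a) across C5–C4a and C8–C8a, in tetralone numbering (C1 ketone, C3 isopropenyl carbon, C4 quaternary carbon). A Hauser–Kraus annulation of a 5-sulfonyl methyl tetronate onto the C4a=C8a double bond of a cyclohexenone builds the whole para-hydroquinone ring at once, with C8–OH peri to the C1 ketone, isopropyl at C7 and methoxy at C6. The annulation precursor is a 4,4,5-trisubstituted cyclohex-2-enone that already holds both stereocentres and the propanoate chain as its tert-butyl ester. It is made from 2-methylcyclohex-2-enone by asymmetric isopropenyl conjugate addition, anti-selective Michael quaternisation and 1,3-carbonyl transposition.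

Key step: step 11

Assumption: the ligand antipode in step 1 is the one that gives the (3R) ketone; the sense of induction for this Grignard–enone pair has to be confirmed on a small scale.
Remark: locants C1–C8a in the running text follow tetralone numbering; systematic names keep their own numbering, and some CIP descriptors change along the route by priority only, not by geometry.

Step 1
Reactants: 1 2-methylcyclohex-2-en-1-one; 2 isopropenylmagnesium bromide
Product: 4 (3R)-2-methyl-3-(prop-1-en-2-yl)cyclohexan-1-one (both C2 epimers), via bromomagnesium enolate 3 (not isolated)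
Conditions: 2 (1.3 equiv, slow addition), CuBr·SMe2 (5 mol %), BINOL-derived bis(1-phenylethyl)phosphoramidite (6 mol %, antipode as assumed above), 2-MeTHF, −78 °C; then 1 M HCl
Reagents that add atoms: none
Why: Copper-catalysed asymmetric conjugate addition of a Grignard reagent to a cyclic enone, in which the chiral monovalent copper–phosphoramidite complex should deliver the isopropenyl group to one enantiotopic face of the β-carbon and thereby set C3 as (R), while C2 is protonated without control because it becomes sp2 again in step 2.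

Step 2
Reactants: 4 (3R)-2-methyl-3-(prop-1-en-2-yl)cyclohexan-1-one; 5 tert-butyl acrylate
Product: 8 tert-butyl 3-[(1S,6S)-1-methyl-2-oxo-6-(prop-1-en-2-yl)cyclohexyl]propanoate, via benzyl imine 6 (not isolated), via adduct imine 7 (not isolated)
Conditions: BnNH2 (1.1 equiv), TsOH (0.5 mol %), toluene, reflux, Dean–Stark; then 5 (1.5 equiv), THF, 60 °C; then 10% aq. AcOH, rt
Reagents that add atoms: water, O
Why: Imine-mediated Michael addition (aza-ene-type reaction of the more substituted secondary enamine tautomer with an acrylate), which is regiospecific for the methyl-bearing α-carbon, should add the acrylate anti to the neighbouring pseudoaxial isopropenyl group so that the quaternary centre forms with the propanoate chain trans to isopropenyl, involves no ester enolate that could oligomerise the acrylate, and ends with hydrolysis back to the ketone.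

Step 3
Reactants: 8 tert-butyl 3-[(1S,6S)-1-methyl-2-oxo-6-(prop-1-en-2-yl)cyclohexyl]propanoate
Product: 11 tert-butyl 3-[(1S,6S)-1-methyl-2-oxo-6-(prop-1-en-2-yl)cyclohex-3-en-1-yl]propanoate, via lithium enolate 9 (not isolated), via silyl enol ether 10 (not isolated)
Conditions: LiN(iPr)2 (1.05 equiv), Me3SiCl, THF, −78 °C; then Pd(OAc)2 (1.05 equiv), MeCN, rt
Reagents that add atoms: none
Why: Saegusa–Ito oxidation, in which the ketone can enolise only towards its CH2 neighbour, the silyl enol ether formed there is dehydrogenated by divalent palladium through β-hydride elimination, and neither stereocentre carries an acidic hydrogen.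

Step 4
Reactants: 11 tert-butyl 3-[(1S,6S)-1-methyl-2-oxo-6-(prop-1-en-2-yl)cyclohex-3-en-1-yl]propanoate
Product: 12 tert-butyl 3-[(3S,4S)-3-methyl-2-oxo-4-(prop-1-en-2-yl)-7-oxabicyclo[4.1.0]heptan-3-yl]propanoate (epoxide diastereomers)
Conditions: 30% aq. H2O2, NaOH (0.2 equiv), MeOH, 0 °C
Reagents that add atoms: hydrogen peroxide, OO
Why: Weitz–Scheffer nucleophilic epoxidation of a cis-disubstituted cyclic enone by hydroperoxide anion, which should leave the unactivated isopropenyl group and the hindered tert-butyl ester untouched and whose facial outcome is irrelevant because both epoxide carbons lose their configuration in steps 5 and 6.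

Step 5
Reactants: 12 tert-butyl 3-[(3S,4S)-3-methyl-2-oxo-4-(prop-1-en-2-yl)-7-oxabicyclo[4.1.0]heptan-3-yl]propanoate
Product: 14 tert-butyl 3-[(1R,6S)-4-hydroxy-1-methyl-6-(prop-1-en-2-yl)cyclohex-2-en-1-yl]propanoate (both C4 epimers), via epoxy hydrazone 13 (not isolated)
Conditions: N2H4·H2O (2.5 equiv), AcOH (0.5 equiv), MeOH, 0 °C → rt, N2 atmosphere
Reagents that add atoms: none
Why: Wharton transposition, in which the epoxy hydrazone opens to an allylic diazene that loses dinitrogen, so that the oxygen stays on the former β-carbon and the double bond forms between the former carbonyl and α-carbons next to the quaternary carbon, while the tert-butyl ester resists hydrazinolysis and exclusion of air prevents diimide reduction of the isopropenyl group.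

Step 6
Reactants: 14 tert-butyl 3-[(1R,6S)-4-hydroxy-1-methyl-6-(prop-1-en-2-yl)cyclohex-2-en-1-yl]propanoate
Product: 15 tert-butyl 3-[(1R,6S)-1-methyl-4-oxo-6-(prop-1-en-2-yl)cyclohex-2-en-1-yl]propanoate
Conditions: Dess–Martin periodinane (1.3 equiv), NaHCO3, CH2Cl2, 0 °C → rt
Reagents that add atoms: none
Why: Dess–Martin oxidation of a secondary allylic alcohol to the enone under buffered conditions, which should convert both carbinol epimers into one compound without affecting the alkene, the ester or the stereocentres.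

Step 7
Reactants: 16 ethyl 2-isopropylacetoacetate (ethyl 2-acetyl-3-methylbutanoate)
Product: 18 4-hydroxy-3-(propan-2-yl)furan-2(5H)-one, via bromo keto ester 17 (not isolated)
Conditions: Br2 (1.0 equiv), CHCl3, 0 °C → rt; then neat, 130 °C
Reagents that add atoms: none
Why: Classical tetronic acid synthesis, in which bromination under the HBr formed leads to the γ-bromo β-keto ester and heating lets the ester oxygen displace bromide intramolecularly with loss of bromoethane to give the 3-alkyltetronic acid.

Step 8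
Reactants: 18 4-hydroxy-3-(propan-2-yl)furan-2(5H)-one
Product: 19 4-methoxy-3-(propan-2-yl)furan-2(5H)-one
Conditions: Me2SO4 (1.2 equiv), K2CO3, acetone, reflux
Reagents that add atoms: dimethyl sulfate, COS(=O)(=O)OC
Why: O-alkylation of a vinylogous acid, which should give mainly the 4-methoxy tetronate because this isomer keeps the lactone carbonyl in conjugation.

Step 9
Reactants: 19 4-methoxy-3-(propan-2-yl)furan-2(5H)-one
Product: 21 4-methoxy-5-(phenylsulfanyl)-3-(propan-2-yl)furan-2(5H)-one (racemic), via lithium furanolate 20 (not isolated)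
Conditions: LiN(iPr)2 (1.1 equiv), THF, −78 °C; then cannulation into PhSO2SPh (1.3 equiv), THF, −78 °C; 1 M HCl
Reagents that add atoms: S-phenyl benzenethiosulfonate, O=S(=O)(Sc1ccccc1)c1ccccc1
Why: Sulfenylation of a lactone dienolate, in which deprotonation of the methyl tetronate at C5 gives an aromatic furanolate that should react with the thiosulfonate at C5 because C3 is blocked by isopropyl, with inverse addition limiting double sulfenylation.

Step 10
Reactants: 21 4-methoxy-5-(phenylsulfanyl)-3-(propan-2-yl)furan-2(5H)-one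
Product: 22 4-methoxy-5-(phenylsulfonyl)-3-(propan-2-yl)furan-2(5H)-one (racemic)
Conditions: mCPBA (2.3 equiv), NaHCO3, CH2Cl2, 0 °C → rt
Reagents that add atoms: 3-chloroperoxybenzoic acid, O=C(OO)c1cccc(Cl)c1
Why: Peracid oxidation of a sulfide to the sulfone through the sulfoxide, which should not epoxidise the electron-poor tetronate double bond and cannot eliminate because C5 has no β-hydrogen.

Step 11
Reactants: 15 tert-butyl 3-[(1R,6S)-1-methyl-4-oxo-6-(prop-1-en-2-yl)cyclohex-2-en-1-yl]propanoate; 22 4-methoxy-5-(phenylsulfonyl)-3-(propan-2-yl)furan-2(5H)-one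
Product: 25 tert-butyl 3-[(1S,2S)-5,8-dihydroxy-7-methoxy-1-methyl-4-oxo-6-(propan-2-yl)-2-(prop-1-en-2-yl)-1,2,3,4-tetrahydronaphthalen-1-yl]propanoate, via lithiated sulfone 23 (not isolated), via ene-trione 24 (not isolated)
Conditions: LiOtBu (3.2 equiv), 22 (1.2 equiv), THF, −78 °C; then 15, −78 °C → rt, argon; AcOH quench, aq. Na2S2O4 wash
Reagents that add atoms: none
Why: LiOtBu deprotonates C5 of 22 to the sulfonyl-stabilised furanolate 23, which adds in Michael fashion to the enone β-carbon of 15 (new bond C5–C4a); the ketone enolate so formed attacks the lactone carbonyl (new bond C8–C8a), the expelled ring oxygen ejects benzenesulfinate, and the ene-trione 24 tautomerises to the hydroquinone. This is a Hauser–Kraus annulation, best known for sulfonyl phthalides and cyclohexenones and applied here to a non-benzo sulfonyl butenolide and a β-carbon flanked by a quaternary centre. The one new ring, the arene, closes by a Dieckmann-type 6-exo-trig attack of the enolate carbon on the lactone carbonyl. No stereocentre is created, and C3 and C4 are not at risk because C4 is quaternary and C3 lies β to the ketone. The step needs regio- and chemoselectivity: polarity fixes the orientation (nucleophilic furanone C5 to the β-carbon, lactone carbonyl to the α-carbon, hence isopropyl at C7 and methoxy at C6), and 15 offers a single acceptor alkene and a tert-butyl ester that resists Claisen attack.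

Step 12
Reactants: 25 tert-butyl 3-[(1S,2S)-5,8-dihydroxy-7-methoxy-1-methyl-4-oxo-6-(propan-2-yl)-2-(prop-1-en-2-yl)-1,2,3,4-tetrahydronaphthalen-1-yl]propanoate
Product: 27 3-[(1S,2S)-5,8-dihydroxy-7-methoxy-1-methyl-4-oxo-6-(propan-2-yl)-2-(prop-1-en-2-yl)-1,2,3,4-tetrahydronaphthalen-1-yl]propanoic acid (CNP0249049.1), via tris-silyl derivative 26 (not isolated)
Conditions: Me3SiOTf (5 equiv), 2,6-lutidine (8 equiv), CH2Cl2, 0 °C → rt, argon; then MeOH/pH 5 phosphate buffer, Na2S2O4
Reagents that add atoms: none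
Why: Silyl triflate-mediated cleavage of a tert-butyl ester, in which O-silylation of the ester triggers loss of 2-methylpropene under lutidine buffering so that no protic acid can add the phenol or the acid across the isopropenyl group, and mild hydrolysis of the silyl ester and aryl silyl ethers under dithionite should give the acid without oxidation to the quinone.

Compound list
1 | 2-methylcyclohex-2-en-1-one | CC1=CCCCC1=O | starting material
2 | isopropenylmagnesium bromide | C=C(C)[Mg]Br | starting material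
3 | bromomagnesium (3S)-2-methyl-3-(prop-1-en-2-yl)cyclohex-1-en-1-olate | C=C(C)[C@@H]1CCCC(O[Mg]Br)=C1C | intermediate
4 | (3R)-2-methyl-3-(prop-1-en-2-yl)cyclohexan-1-one (both C2 epimers) | C=C(C)[C@@H]1CCCC(=O)C1C | intermediate
5 | tert-butyl acrylate | C=CC(=O)OC(C)(C)C | starting material
6 | (3R)-N-benzyl-2-methyl-3-(prop-1-en-2-yl)cyclohexan-1-imine (both C2 epimers) | C=C(C)[C@@H]1CCCC(=NCc2ccccc2)C1C | intermediate
7 | tert-butyl 3-[(1S,6S)-2-(benzylimino)-1-methyl-6-(prop-1-en-2-yl)cyclohexyl]propanoate | C=C(C)[C@@H]1CCCC(=NCc2ccccc2)[C@@]1(C)CCC(=O)OC(C)(C)C | intermediate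
8 | tert-butyl 3-[(1S,6S)-1-methyl-2-oxo-6-(prop-1-en-2-yl)cyclohexyl]propanoate | C=C(C)[C@@H]1CCCC(=O)[C@@]1(C)CCC(=O)OC(C)(C)C | intermediate
9 | lithium (5S,6S)-6-(3-tert-butoxy-3-oxopropyl)-6-methyl-5-(prop-1-en-2-yl)cyclohex-1-en-1-olate | C=C(C)[C@@H]1CCC=C(O[Li])[C@@]1(C)CCC(=O)OC(C)(C)C | intermediate
10 | tert-butyl 3-[(1S,6S)-1-methyl-6-(prop-1-en-2-yl)-2-(trimethylsilyloxy)cyclohex-2-en-1-yl]propanoate | C=C(C)[C@@H]1CCC=C(O[Si](C)(C)C)[C@@]1(C)CCC(=O)OC(C)(C)C | intermediate
11 | tert-butyl 3-[(1S,6S)-1-methyl-2-oxo-6-(prop-1-en-2-yl)cyclohex-3-en-1-yl]propanoate | C=C(C)[C@@H]1CC=CC(=O)[C@@]1(C)CCC(=O)OC(C)(C)C | intermediate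
12 | tert-butyl 3-[(3S,4S)-3-methyl-2-oxo-4-(prop-1-en-2-yl)-7-oxabicyclo[4.1.0]heptan-3-yl]propanoate (epoxide diastereomers) | C=C(C)[C@@H]1CC2OC2C(=O)[C@@]1(C)CCC(=O)OC(C)(C)C | intermediate
13 | tert-butyl 3-[(3S,4S)-2-hydrazinylidene-3-methyl-4-(prop-1-en-2-yl)-7-oxabicyclo[4.1.0]heptan-3-yl]propanoate | C=C(C)[C@@H]1CC2OC2C(=NN)[C@@]1(C)CCC(=O)OC(C)(C)C | intermediate
14 | tert-butyl 3-[(1R,6S)-4-hydroxy-1-methyl-6-(prop-1-en-2-yl)cyclohex-2-en-1-yl]propanoate (both C4 epimers) | C=C(C)[C@@H]1CC(O)C=C[C@@]1(C)CCC(=O)OC(C)(C)C | intermediate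
15 | tert-butyl 3-[(1R,6S)-1-methyl-4-oxo-6-(prop-1-en-2-yl)cyclohex-2-en-1-yl]propanoate | C=C(C)[C@@H]1CC(=O)C=C[C@@]1(C)CCC(=O)OC(C)(C)C | intermediate
16 | ethyl 2-isopropylacetoacetate | CCOC(=O)C(C(C)C)C(C)=O | starting material
17 | ethyl 4-bromo-3-oxo-2-(propan-2-yl)butanoate | CCOC(=O)C(C(C)C)C(=O)CBr | intermediate
18 | 4-hydroxy-3-(propan-2-yl)furan-2(5H)-one | CC(C)C1=C(O)COC1=O | intermediate
19 | 4-methoxy-3-(propan-2-yl)furan-2(5H)-one | COC1=C(C(C)C)C(=O)OC1 | intermediate
20 | lithium 4-methoxy-3-(propan-2-yl)furan-2-olate | COc1coc(O[Li])c1C(C)C | intermediate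
21 | 4-methoxy-5-(phenylsulfanyl)-3-(propan-2-yl)furan-2(5H)-one (racemic) | COC1=C(C(C)C)C(=O)OC1Sc1ccccc1 | intermediate
22 | 4-methoxy-5-(phenylsulfonyl)-3-(propan-2-yl)furan-2(5H)-one (racemic) | COC1=C(C(C)C)C(=O)OC1S(=O)(=O)c1ccccc1 | intermediate
23 | lithium 5-(benzenesulfonyl)-4-methoxy-3-(propan-2-yl)furan-2-olate | COc1c(S(=O)(=O)c2ccccc2)oc(O[Li])c1C(C)C | intermediate
24 | tert-butyl 3-[(1S,2S)-7-methoxy-1-methyl-4,5,8-trioxo-6-(propan-2-yl)-2-(prop-1-en-2-yl)-1,2,3,4,4a,5,8,8a-octahydronaphthalen-1-yl]propanoate | C=C(C)[C@@H]1CC(=O)C2C(=O)C(C(C)C)=C(OC)C(=O)C2[C@@]1(C)CCC(=O)OC(C)(C)C | intermediate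
25 | tert-butyl 3-[(1S,2S)-5,8-dihydroxy-7-methoxy-1-methyl-4-oxo-6-(propan-2-yl)-2-(prop-1-en-2-yl)-1,2,3,4-tetrahydronaphthalen-1-yl]propanoate | C=C(C)[C@@H]1CC(=O)c2c(O)c(C(C)C)c(OC)c(O)c2[C@@]1(C)CCC(=O)OC(C)(C)C | intermediate
26 | trimethylsilyl 3-[(1S,2S)-7-methoxy-1-methyl-4-oxo-6-(propan-2-yl)-2-(prop-1-en-2-yl)-5,8-bis(trimethylsilyloxy)-1,2,3,4-tetrahydronaphthalen-1-yl]propanoate | C=C(C)[C@@H]1CC(=O)c2c(O[Si](C)(C)C)c(C(C)C)c(OC)c(O[Si](C)(C)C)c2[C@@]1(C)CCC(=O)O[Si](C)(C)C | intermediate
27 | 3-[(1S,2S)-5,8-dihydroxy-7-methoxy-1-methyl-4-oxo-6-(propan-2-yl)-2-(prop-1-en-2-yl)-1,2,3,4-tetrahydronaphthalen-1-yl]propanoic acid (CNP0249049.1) | C=C(C)[C@@H]1CC(=O)c2c(O)c(C(C)C)c(OC)c(O)c2[C@@]1(C)CCC(=O)O | target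

Total step count: 12.
Longest linear sequence: 8 steps (steps 1 to 6, then 11 and 12); the donor branch (steps 7 to 10) joins at step 11.

Steps most likely to fail

Step 11. The conjugate addition may stall because a fully substituted sulfonyl carbanion must attack a β-carbon flanked by the quaternary C4. The anion could then decay by loss of sulfinate, or the enone could be consumed by base before annulation. The fallback sets out from 19 and 15 and returns at 25. The tetronate 19 is silylated (TBSOTf, Et3N, CH2Cl2, 0 °C) to the silyloxyfuran tert-butyl{[4-methoxy-3-(propan-2-yl)furan-2-yl]oxy}dimethylsilane F1. A Lewis-acid-promoted vinylogous Mukaiyama–Michael addition of F1 to 15 (BF3·OEt2, CH2Cl2, −78 °C, aqueous work-up) joins furanone C5, now free of the sulfonyl group, to the enone β-carbon. It should give the keto butenolide tert-butyl 3-[(1S,6S)-2-[3-methoxy-5-oxo-4-(propan-2-yl)-2,5-dihydrofuran-2-yl]-1-methyl-4-oxo-6-(prop-1-en-2-yl)cyclohexyl]propanoate F2 as a mixture at the two new centres, which are lost later. KOtBu in THF then closes the ring by intramolecular Claisen condensation of the ketone enolate on the lactone, giving the hydroxy diketone tert-butyl 3-[(1S,2S)-8-hydroxy-7-methoxy-1-methyl-4,5-dioxo-6-(propan-2-yl)-2-(prop-1-en-2-yl)-1,2,3,4,4a,5,8,8a-octahydronaphthalen-1-yl]propanoate F3. Dess–Martin oxidation of its allylic carbinol gives the ene-trione 24, which tautomerises to 25.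

Step 1. Enantioselectivity may be low, because alkenyl Grignard reagents are transferred through less ordered copper intermediates than alkyl ones and the uncatalysed background addition is fast. The fallback sets out from 2 and returns at 4; a sulfinyl auxiliary replaces the chiral catalyst. Commercial 6-bromo-1,4-dioxaspiro[4.5]dec-6-ene is lithiated (n-BuLi, THF, −78 °C) and sulfinylated with (1R,2S,5R)-menthyl (S)-4-methylbenzenesulfinate to (S)-6-(4-methylbenzenesulfinyl)-1,4-dioxaspiro[4.5]dec-6-ene F4. Its ketal is hydrolysed (CuSO4, acetone) to (S)-2-(4-methylbenzenesulfinyl)cyclohex-2-en-1-one F5. ZnBr2-chelated conjugate addition of 2 (THF, −78 °C) on the face opposite to the tolyl group should give (3S)-2-[(R)-4-methylbenzenesulfinyl]-3-(prop-1-en-2-yl)cyclohexan-1-one F6. C-methylation of this β-keto sulfoxide (NaH, MeI, THF) gives (3S)-2-methyl-2-[(S)-4-methylbenzenesulfinyl]-3-(prop-1-en-2-yl)cyclohexan-1-one F7. Aluminium amalgam (Al/Hg, aqueous THF) then cleaves the C–S bond to 4.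

Step 5. Hydrazone formation at the carbonyl next to the quaternary carbon may be slow, so that hydrazine opens the epoxide instead or the diazene partitions to reduced by-products; adventitious diimide could also saturate the isopropenyl group. The fallback sets out from 8 and returns at 15, replacing steps 3 to 6. The ketone is converted (KN(SiMe3)2, PhNTf2, THF, −78 °C) to the enol triflate tert-butyl 3-[(1S,6S)-1-methyl-6-(prop-1-en-2-yl)-2-{[(trifluoromethyl)sulfonyl]oxy}cyclohex-2-en-1-yl]propanoate F8. Formate reduction under palladium catalysis (Pd(OAc)2, PPh3, Bu3N, HCO2H, DMF, 60 °C) gives the cyclohexene tert-butyl 3-[(1R,6S)-1-methyl-6-(prop-1-en-2-yl)cyclohex-2-en-1-yl]propanoate F9. Allylic oxidation of its only ring allylic methylene (CrO3·3,5-dimethylpyrazole, CH2Cl2, −20 °C) should give 15 directly; its selectivity over the allylic positions of the isopropenyl group rests on the greater reactivity of the ring CH2 and is the weak point of this alternative.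

Further compounds
F1 | step 11 | tert-butyl{[4-methoxy-3-(propan-2-yl)furan-2-yl]oxy}dimethylsilane | COc1coc(O[Si](C)(C)C(C)(C)C)c1C(C)C
F2 | step 11 | tert-butyl 3-[(1S,6S)-2-[3-methoxy-5-oxo-4-(propan-2-yl)-2,5-dihydrofuran-2-yl]-1-methyl-4-oxo-6-(prop-1-en-2-yl)cyclohexyl]propanoate (mixture at the two new centres) | C=C(C)[C@@H]1CC(=O)CC(C2OC(=O)C(C(C)C)=C2OC)[C@@]1(C)CCC(=O)OC(C)(C)C
F3 | step 11 | tert-butyl 3-[(1S,2S)-8-hydroxy-7-methoxy-1-methyl-4,5-dioxo-6-(propan-2-yl)-2-(prop-1-en-2-yl)-1,2,3,4,4a,5,8,8a-octahydronaphthalen-1-yl]propanoate (mixture at the new centres) | C=C(C)[C@@H]1CC(=O)C2C(=O)C(C(C)C)=C(OC)C(O)C2[C@@]1(C)CCC(=O)OC(C)(C)C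
F4 | step 1 | (S)-6-(4-methylbenzenesulfinyl)-1,4-dioxaspiro[4.5]dec-6-ene | Cc1ccc(cc1)[S@](=O)C1=CCCCC12OCCO2
F5 | step 1 | (S)-2-(4-methylbenzenesulfinyl)cyclohex-2-en-1-one | Cc1ccc(cc1)[S@](=O)C1=CCCCC1=O
F6 | step 1 | (3S)-2-[(R)-4-methylbenzenesulfinyl]-3-(prop-1-en-2-yl)cyclohexan-1-one (C2 epimers) | C=C(C)[C@@H]1CCCC(=O)C1[S@@](=O)c1ccc(C)cc1
F7 | step 1 | (3S)-2-methyl-2-[(S)-4-methylbenzenesulfinyl]-3-(prop-1-en-2-yl)cyclohexan-1-one (C2 epimers) | C=C(C)[C@@H]1CCCC(=O)C1(C)[S@@](=O)c1ccc(C)cc1
F8 | step 5 | tert-butyl 3-[(1S,6S)-1-methyl-6-(prop-1-en-2-yl)-2-{[(trifluoromethyl)sulfonyl]oxy}cyclohex-2-en-1-yl]propanoate | C=C(C)[C@@H]1CCC=C(OS(=O)(=O)C(F)(F)F)[C@@]1(C)CCC(=O)OC(C)(C)C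
F9 | step 5 | tert-butyl 3-[(1R,6S)-1-methyl-6-(prop-1-en-2-yl)cyclohex-2-en-1-yl]propanoate | C=C(C)[C@@H]1CCC=C[C@@]1(C)CCC(=O)OC(C)(C)C
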